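**Retrosynthetic overview**
- Last bond: C3 of 2-hydroxy-5-methoxy-1,4-benzoquinone (two steps from benzoquinone) to the allylic CH2, by Pd-catalysed dehydrative C-allylation with an (E)-allylic alcohol.
- (E)-trisubstituted alkene: Zr-catalysed methylalumination of a terminal alkyne, then formaldehyde.
- Cyclohexene ring (the only ring built): one-carbon ring expansion of a cyclopentanone with Me3SiCHN2; the silicon then fixes the ring alkene by Peterson olefination.
- Secondary methyl stereocentre: stereospecific semipinacol 1,2-methyl shift (inversion) onto an α-mesyloxy carbon whose C–O bond is set by Shi oxidation.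
- Quaternary centre: Cu-catalysed asymmetric conjugate addition of a silyl-protected butynyl Grignard reagent to 3-methylcyclopent-2-enone.

Assumption: the absolute sense of the two catalyst-controlled steps (ligand antipode in step 1, ketone antipode in step 2) is taken from the usual transition-state models and would be confirmed on the first intermediates.

**Step 1**
Reactants: 1 3-methylcyclopent-2-en-1-one; 2 (4-bromobut-1-yn-1-yl)trimethylsilane
Product: 5 triethyl({(3S)-3-methyl-3-[4-(trimethylsilyl)but-3-yn-1-yl]cyclopent-1-en-1-yl}oxy)silane, via Grignard reagent 3 (not isolated), via magnesium enolate 4 (not isolated)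
Conditions: 2, Mg, Et2O; then 1, Cu(OTf)2 (3 mol%), chiral C2-symmetric imidazolinium salt (NHC precursor, 4 mol%, antipode giving the S adduct), Et2O, −30 °C; then Et3SiCl, Et3N, DMPU, −30 → 20 °C
Reagents that add atoms: chlorotriethylsilane, CC[Si](CC)(CC)Cl
Why: Copper–NHC-catalysed asymmetric conjugate addition of a primary alkyl Grignard reagent to a β-methyl cyclic enone sets the quaternary centre by ligand-controlled face selection, and O-silylation of the regiodefined magnesium enolate fixes the enol ether towards C2.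

**Step 2**
Reactants: 5 triethyl({(3S)-3-methyl-3-[4-(trimethylsilyl)but-3-yn-1-yl]cyclopent-1-en-1-yl}oxy)silane
Product: 7 (2R,3S)-2-hydroxy-3-methyl-3-[4-(trimethylsilyl)but-3-yn-1-yl]cyclopentan-1-one, via silyloxy epoxide 6 (not isolated)
Conditions: D-fructose-derived Shi ketone (1,2:4,5-di-O-isopropylidene-β-D-erythro-2,3-hexodiulo-2,6-pyranose, 30 mol%), KHSO5 (as 2KHSO5·KHSO4·K2SO4), K2CO3, Bu4NHSO4, MeCN–CH2(OMe)2–aq. buffer, 0 °C; then citric acid, THF–H2O, 20 °C
Reagents that add atoms: potassium peroxymonosulfate, [K+].[O-]S(=O)(=O)OO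
Why: Shi asymmetric epoxidation of the silyl enol ether (Rubottom-type oxidation) puts oxygen on the C2 face cis to the C3 methyl under catalyst control, because methyl and CH2 on the neighbouring quaternary carbon give almost no substrate bias.

**Step 3**
Reactants: 7 (2R,3S)-2-hydroxy-3-methyl-3-[4-(trimethylsilyl)but-3-yn-1-yl]cyclopentan-1-one
Product: 8 (1R,2S)-2-methyl-5-oxo-2-[4-(trimethylsilyl)but-3-yn-1-yl]cyclopentyl methanesulfonate
Conditions: MsCl, Et3N, CH2Cl2, −20 °C
Reagents that add atoms: methanesulfonyl chloride, CS(=O)(=O)Cl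
Why: O-sulfonylation through the sulfene pathway works on hindered secondary alcohols and, kept cold, does not touch the C–O stereocentre.

**Step 4**
Reactants: 8 (1R,2S)-2-methyl-5-oxo-2-[4-(trimethylsilyl)but-3-yn-1-yl]cyclopentyl methanesulfonate
Product: 10 (2S,3S)-2,3-dimethyl-3-[4-(trimethylsilyl)but-3-yn-1-yl]cyclopentan-1-one, via bromomagnesium alkoxide 9 (not isolated)
Conditions: MeMgBr (1.1 equiv), toluene–Et2O, −78 °C; then 40 °C
Reagents that add atoms: methylmagnesium bromide, C[Mg]Br
Why: Semipinacol rearrangement (Tiffeneau/Tsuchihashi–Suzuki type): MeMgBr adds to the ketone anti to the α-mesyloxy group, and the methyl, now antiperiplanar to C–OMs, undergoes a 1,2-shift with inversion at C2, so the new methyl ends cis to the butynyl chain and trans to the C3 methyl; ring contraction to a cyclobutane is disfavoured.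

**Step 5**
Reactants: 10 (2S,3S)-2,3-dimethyl-3-[4-(trimethylsilyl)but-3-yn-1-yl]cyclopentan-1-one
Product: 11 (2S,3S)-2,3-dimethyl-6-(trimethylsilyl)-3-[4-(trimethylsilyl)but-3-yn-1-yl]cyclohexan-1-one (both C6 epimers)
Conditions: Me3SiCHN2, Sc(OTf)3 (10 mol%), toluene, −20 → 0 °C
Reagents that add atoms: (trimethylsilyl)diazomethane, C[Si](C)(C)C=[N+]=[N-]
Why: Lewis-acid-catalysed diazoalkane ring expansion (Tiffeneau–Demjanov-type 1,2-alkyl shift): the unhindered CH2, not the CH(Me) next to the quaternary carbon, migrates with loss of N2, giving the six-membered α-silyl ketone without base, so C2 and C3 are untouched.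

**Step 6**
Reactants: 11 (2S,3S)-2,3-dimethyl-6-(trimethylsilyl)-3-[4-(trimethylsilyl)but-3-yn-1-yl]cyclohexan-1-one (both C6 epimers)
Product: 13 trimethyl{4-[(1R,2S)-1,2,3-trimethylcyclohex-3-en-1-yl]but-1-yn-1-yl}silane, via lithium alkoxide 12 (not isolated)
Conditions: MeLi, CeCl3, THF, −78 °C; then 1 M HCl, THF, 20 °C
Reagents that add atoms: methyllithium, [Li]C
Why: Organocerium addition to the hindered α-silyl ketone followed by acid-promoted Peterson elimination places the alkene only between the carbinol carbon and the silicon-bearing carbon, whichever diastereomer of the β-hydroxysilane forms.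

**Step 7**
Reactants: 13 trimethyl{4-[(1R,2S)-1,2,3-trimethylcyclohex-3-en-1-yl]but-1-yn-1-yl}silane
Product: 14 4-[(1R,2S)-1,2,3-trimethylcyclohex-3-en-1-yl]but-1-yne
Conditions: K2CO3 (cat.), MeOH, 20 °C
Reagents that add atoms: none
Why: Methoxide-mediated protodesilylation of the alkynylsilane frees the terminal alkyne and leaves the ring alkene and both stereocentres alone.

**Step 8**
Reactants: 14 4-[(1R,2S)-1,2,3-trimethylcyclohex-3-en-1-yl]but-1-yne
Product: 16 (2E)-3-methyl-5-[(1R,2S)-1,2,3-trimethylcyclohex-3-en-1-yl]pent-2-en-1-ol, via alkenylalane 15 (not isolated)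
Conditions: Me3Al, Cp2ZrCl2 (20 mol%), CH2Cl2, 0 → 20 °C; then (CH2O)n, 20 °C; H2O work-up
Reagents that add atoms: trimethylaluminium, C[Al](C)C; paraformaldehyde (as formaldehyde), C=O
Why: Negishi zirconium-catalysed carboalumination adds Me and Al syn across the terminal alkyne with the methyl on the internal carbon, and the alkenylalane attacks formaldehyde with retention, giving the (E)-trisubstituted allylic alcohol while the ring alkene is inert.

**Step 9**
Reactants: 17 cyclohexa-2,5-diene-1,4-dione (1,4-benzoquinone)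
Product: 18 2,5-dimethoxycyclohexa-2,5-diene-1,4-dione
Conditions: MeOH, ZnCl2, 65 °C
Reagents that add atoms: methanol, CO
Why: ZnCl2-promoted conjugate addition of methanol to benzoquinone, with excess quinone reoxidising each hydroquinone adduct, gives the 2,5-dimethoxyquinone.

**Step 10**
Reactants: 18 2,5-dimethoxycyclohexa-2,5-diene-1,4-dione
Product: 19 2-hydroxy-5-methoxycyclohexa-2,5-diene-1,4-dione
Conditions: NaOH (1.0 equiv), H2O–1,4-dioxane, 0 → 20 °C; then HCl
Reagents that add atoms: sodium hydroxide, [Na+].[OH-]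
Why: Addition–elimination of hydroxide on one vinylogous ester stops at the mono-hydrolysed stage because the resulting delocalised hydroxyquinonate anion resists a second attack.

**Step 11**
Reactants: 16 (2E)-3-methyl-5-[(1R,2S)-1,2,3-trimethylcyclohex-3-en-1-yl]pent-2-en-1-ol; 19 2-hydroxy-5-methoxycyclohexa-2,5-diene-1,4-dione
Product: 20 metachromin C, 2-hydroxy-5-methoxy-3-{(2E)-3-methyl-5-[(1R,2S)-1,2,3-trimethylcyclohex-3-en-1-yl]pent-2-en-1-yl}cyclohexa-2,5-diene-1,4-dione
Conditions: Pd(PPh3)4 (5 mol%), 1,4-dioxane, 60 °C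
Reagents that add atoms: none
Why: Proposed new method: direct dehydrative Tsuji–Trost C-allylation of a 2-hydroxy-1,4-benzoquinone with a free trisubstituted allylic alcohol, in which the acidic hydroxyquinone protonates the alcohol so that zerovalent palladium ionises it to a π-allyl complex paired with the hydroxyquinonate, whose C3 attacks the unsubstituted allyl terminus faster than syn/anti isomerisation (linear product, E retained, no new stereocentre) while any O-allyl ether re-ionises to the more stable C-allyl quinone; the closest known reactions are palladium-catalysed C-allylations of 2-hydroxy-1,4-naphthoquinone, 4-hydroxycoumarins and cyclic 1,3-diones with allylic alcohols or carbonates.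

**Compound list**
1 | 3-methylcyclopent-2-en-1-one | CC1=CC(=O)CC1 | starting material
2 | (4-bromobut-1-yn-1-yl)trimethylsilane | C[Si](C)(C)C#CCCBr | starting material
3 | [4-(trimethylsilyl)but-3-yn-1-yl]magnesium bromide | C[Si](C)(C)C#CCC[Mg]Br | intermediate
4 | bromomagnesium (3S)-3-methyl-3-[4-(trimethylsilyl)but-3-yn-1-yl]cyclopent-1-en-1-olate | C[Si](C)(C)C#CCC[C@@]1(C)CCC(O[Mg]Br)=C1 | intermediate
5 | triethyl({(3S)-3-methyl-3-[4-(trimethylsilyl)but-3-yn-1-yl]cyclopent-1-en-1-yl}oxy)silane | C[Si](C)(C)C#CCC[C@@]1(C)CCC(O[Si](CC)(CC)CC)=C1 | intermediate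
6 | triethyl({(1R,4S,5R)-4-methyl-4-[4-(trimethylsilyl)but-3-yn-1-yl]-6-oxabicyclo[3.1.0]hexan-1-yl}oxy)silane (epoxide oxygen cis to the ring methyl) | C[Si](C)(C)C#CCC[C@@]1(C)CC[C@]2(O[Si](CC)(CC)CC)O[C@H]12 | intermediate
7 | (2R,3S)-2-hydroxy-3-methyl-3-[4-(trimethylsilyl)but-3-yn-1-yl]cyclopentan-1-one | C[Si](C)(C)C#CCC[C@@]1(C)CCC(=O)[C@@H]1O | intermediate
8 | (1R,2S)-2-methyl-5-oxo-2-[4-(trimethylsilyl)but-3-yn-1-yl]cyclopentyl methanesulfonate | C[Si](C)(C)C#CCC[C@@]1(C)CCC(=O)[C@@H]1OS(C)(=O)=O | intermediate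
9 | bromomagnesium alkoxide of (1R,2S,5S)-5-hydroxy-2,5-dimethyl-2-[4-(trimethylsilyl)but-3-yn-1-yl]cyclopentyl methanesulfonate | C[Si](C)(C)C#CCC[C@@]1(C)CC[C@](C)(O[Mg]Br)[C@@H]1OS(C)(=O)=O | intermediate
10 | (2S,3S)-2,3-dimethyl-3-[4-(trimethylsilyl)but-3-yn-1-yl]cyclopentan-1-one | C[Si](C)(C)C#CCC[C@@]1(C)CCC(=O)[C@H]1C | intermediate
11 | (2S,3S)-2,3-dimethyl-6-(trimethylsilyl)-3-[4-(trimethylsilyl)but-3-yn-1-yl]cyclohexan-1-one (both C6 epimers) | C[Si](C)(C)C#CCC[C@@]1(C)CCC([Si](C)(C)C)C(=O)[C@H]1C | intermediate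
12 | lithium (2S,3S)-1,2,3-trimethyl-6-(trimethylsilyl)-3-[4-(trimethylsilyl)but-3-yn-1-yl]cyclohexan-1-olate (C1 and C6 epimers) | C[Si](C)(C)C#CCC[C@@]1(C)CCC([Si](C)(C)C)C(C)(O[Li])[C@H]1C | intermediate
13 | trimethyl{4-[(1R,2S)-1,2,3-trimethylcyclohex-3-en-1-yl]but-1-yn-1-yl}silane | C[Si](C)(C)C#CCC[C@@]1(C)CCC=C(C)[C@H]1C | intermediate
14 | 4-[(1R,2S)-1,2,3-trimethylcyclohex-3-en-1-yl]but-1-yne | C#CCC[C@@]1(C)CCC=C(C)[C@H]1C | intermediate
15 | dimethyl{(1E)-2-methyl-4-[(1R,2S)-1,2,3-trimethylcyclohex-3-en-1-yl]but-1-en-1-yl}alumane | C[Al](C)/C=C(\C)CC[C@@]1(C)CCC=C(C)[C@H]1C | intermediate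
16 | (2E)-3-methyl-5-[(1R,2S)-1,2,3-trimethylcyclohex-3-en-1-yl]pent-2-en-1-ol | OC/C=C(\C)CC[C@@]1(C)CCC=C(C)[C@H]1C | intermediate
17 | cyclohexa-2,5-diene-1,4-dione (1,4-benzoquinone) | O=C1C=CC(=O)C=C1 | starting material
18 | 2,5-dimethoxycyclohexa-2,5-diene-1,4-dione | COC1=CC(=O)C(OC)=CC1=O | intermediate
19 | 2-hydroxy-5-methoxycyclohexa-2,5-diene-1,4-dione | COC1=CC(=O)C(O)=CC1=O | intermediate
20 | metachromin C, 2-hydroxy-5-methoxy-3-{(2E)-3-methyl-5-[(1R,2S)-1,2,3-trimethylcyclohex-3-en-1-yl]pent-2-en-1-yl}cyclohexa-2,5-diene-1,4-dione | COC1=CC(=O)C(O)=C(C/C=C(\C)CC[C@@]2(C)CCC=C(C)[C@H]2C)C1=O | target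

**Step count and risks**
Total steps: 11. Longest linear sequence: 9 (steps 1–8 and 11; steps 9 and 10 make the quinone partner).

The three steps most likely to fail:

Risk at step 2 (turnover and face selectivity of the dioxirane on a hindered enol ether next to a quaternary carbon). The fallback sets out from the magnesium enolate 4 and comes back to the route at 7. The enolate is not silylated but oxidised in the same flask at −78 °C with (+)-(camphorsulfonyl)oxaziridine, or its antipode if the sense is mismatched. This is a reagent-controlled enolate hydroxylation in place of an alkene epoxidation, and it makes no compound outside the list (F0).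

Risk at step 4 (the 1,2-methyl shift has to deliver carbon to a secondary centre flanked by a quaternary carbon, and the Grignard reagent may enolise 8). The fallback sets out from the magnesium enolate 4 and comes back at 10. The enolate is C-methylated directly (MeI, DMPU, −30 °C), a plain enolate alkylation with little facial bias. It gives 10 together with its C2 epimer (2R,3S)-2,3-dimethyl-3-[4-(trimethylsilyl)but-3-yn-1-yl]cyclopentan-1-one F1, which is removed by preparative chromatography.

Risk at step 11 (the new step: quinone-mediated oxidation of the palladium catalyst, O- versus C-allylation, or partial E/Z scrambling could intervene). The fallback uses known chemistry, sets out from 16 and comes back at 20. The alcohol is converted with CBr4 and PPh3 (CH2Cl2, 0 °C) into (2E)-1-bromo-3-methyl-5-[(1R,2S)-1,2,3-trimethylcyclohex-3-en-1-yl]pent-2-ene F2. Separately 19 is deprotonated with LiH in DMSO to lithium 4-methoxy-3,6-dioxocyclohexa-1,4-dien-1-olate F3, which is C-alkylated by the bromide at 25 °C, the classical allylation of hydroxyquinone salts.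

Further compounds
F0 | step 2 | none | none
F1 | step 4 | (2R,3S)-2,3-dimethyl-3-[4-(trimethylsilyl)but-3-yn-1-yl]cyclopentan-1-one | C[Si](C)(C)C#CCC[C@@]1(C)CCC(=O)[C@@H]1C
F2 | step 11 | (2E)-1-bromo-3-methyl-5-[(1R,2S)-1,2,3-trimethylcyclohex-3-en-1-yl]pent-2-ene | BrC/C=C(\C)CC[C@@]1(C)CCC=C(C)[C@H]1C
F3 | step 11 | lithium 4-methoxy-3,6-dioxocyclohexa-1,4-dien-1-olate | [Li+].COC1=CC(=O)C([O-])=CC1=O
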